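**Plan**
1. Numbering: chain C1 (CH2OH of the arm on the ether CH) to C16 (CH2OH of the arm on the quaternary carbon), C17 = lactone carbonyl; core atoms C6 (ether CH), C7 (C–Me, lactone O7), C8, C9, C10 (CHOH), C11 (quaternary); O6 is the ring ether oxygen, O8 an oxygen placed temporarily on C8.
2. Retrosynthetic cuts: lactone C17–O7; then C10–C11 with return of a C17–O8 ester bond (retro-[3,3]) to a 1,4-dioxepan-2-one carrying C8–C9=C10–OPMB; then C17–O8, C8–C9, the ether O6–C11, C6–C7 and C13–C14.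
3. Enabling feature: in the oxepane (O6, C6–C11) the adjacent stereocentres C10 and C11 lie two carbons from C8, and C11 bears both the ether oxygen and the carboxyl carbon. An ester oxygen on an allylic C8 (C8–C9=C10) can therefore pass C10 to C11 while the seven-membered lactone (C17, C11, O6, C6, C7, C8, O8) turns into the seven-membered ether ring.
4. Forward: nerol gives the C1–C6 aldehyde; lactic acid dioxolanone aldol (C6–C7); Williamson ether with the C11–C16 bromo acid (made by Negishi coupling); (E)-alkoxyvinylzinc addition (C8–C9); lactonisation to the dioxepanone; Ireland–Claisen to the oxepene; alkene reduction; bridging lactone; deprotection.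
5. Stereochemistry: C7 from (R)-lactic acid (acetal-relayed, retention), C6 from the aldol chair, C8 from Felkin–Anh addition, C11 from C8 through the ring-enforced boat, C10 from the (E)-enol ether; 2Z from nerol, 14Z from anti-carbomagnesiation of propargyl alcohol.

Key step: step 21

Remark: TBDPS = tert-butyldiphenylsilyl, TES = triethylsilyl, PMB = 4-methoxybenzyl; the chain locants defined above are used in names; C11 is carried as a mixture of epimers from the etherification to the key step, where enolisation makes it planar.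

**Route**

Step 1
Reactants: 1 prop-2-yn-1-ol
Product: 3 (2Z)-3-iodo-2-methylprop-2-en-1-ol, via alkenylmagnesium alkoxide 2 (not isolated)
Conditions: MeMgBr (2.5 equiv), CuI (10 mol%), THF/Et2O, −10 °C to rt; then I2, −10 °C
Reagents that add atoms: methylmagnesium bromide, C[Mg]Br; iodine, II
Why: Copper-catalysed anti-carbomagnesiation of the propargylic alkoxide puts methyl on C2 and magnesium on C3 cis to CH2O through a five-membered chelate, and iodinolysis with retention should give the Z iodide.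

Step 2
Reactants: 3 (2Z)-3-iodo-2-methylprop-2-en-1-ol
Product: 4 tert-butyl{[(2Z)-3-iodo-2-methylprop-2-en-1-yl]oxy}diphenylsilane
Conditions: TBDPSCl, imidazole, CH2Cl2, 0 °C to rt
Reagents that add atoms: tert-butyl(chloro)diphenylsilane, CC(C)(C)[Si](Cl)(c1ccccc1)c1ccccc1
Why: Imidazole-promoted silylation of the primary allylic alcohol leaves the alkenyl iodide and its geometry untouched.

Step 3
Reactants: 4 tert-butyl{[(2Z)-3-iodo-2-methylprop-2-en-1-yl]oxy}diphenylsilane; 5 (4-ethoxy-4-oxobutyl)zinc bromide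
Product: 6 ethyl (5Z)-7-(TBDPSO)-6-methylhept-5-enoate
Conditions: PdCl2(dppf) (5 mol%), THF, rt to 50 °C
Reagents that add atoms: none
Why: Negishi sp3–sp2 cross-coupling of the ester-bearing alkylzinc with the alkenyl iodide proceeds with retention of the Z geometry, the bidentate ferrocenyl phosphine holding back beta-hydride elimination.

Step 4
Reactants: 6 ethyl (5Z)-7-(TBDPSO)-6-methylhept-5-enoate
Product: 8 ethyl (5Z)-2-bromo-7-(TBDPSO)-6-methylhept-5-enoate (racemic), via lithium enolate 7 (not isolated)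
Conditions: LiN(iPr)2, THF, −78 °C; then CBr4, −78 °C; AcOH quench
Reagents that add atoms: tetrabromomethane, BrC(Br)(Br)Br
Why: Electrophilic alpha-bromination of the ester lithium enolate by bromine transfer from CBr4 leaves the alkene alone, and the racemate suffices because C11 is later planarised.

Step 5
Reactants: 8 ethyl (5Z)-2-bromo-7-(TBDPSO)-6-methylhept-5-enoate
Product: 9 (5Z)-2-bromo-7-(TBDPSO)-6-methylhept-5-enoic acid (racemic)
Conditions: LiOH, THF/H2O, 0 °C; then 1 M HCl to pH 3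
Reagents that add atoms: lithium hydroxide, [Li+].[OH-]
Why: Saponification at the ester carbonyl is faster at 0 °C than hydroxide displacement of the secondary bromide, so the free 2-bromo acid should result.

Step 6
Reactants: 10 (4-methoxyphenyl)methanol; 11 trichloroethene
Product: 12 1-({[(E)-1,2-dichloroethenyl]oxy}methyl)-4-methoxybenzene
Conditions: KH, THF, −50 °C to rt
Reagents that add atoms: none
Why: The potassium alkoxide dehydrochlorinates trichloroethene to dichloroacetylene and adds to it anti (addition–protonation), the standard route to 1,2-dichlorovinyl ethers.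

Step 7
Reactants: 12 1-({[(E)-1,2-dichloroethenyl]oxy}methyl)-4-methoxybenzene
Product: 14 1-[(ethynyloxy)methyl]-4-methoxybenzene, via lithium alkoxyacetylide 13 (not isolated)
Conditions: n-BuLi (2.2 equiv), THF, −78 to −40 °C; then MeOH, −78 °C; work-up and storage below 0 °C
Reagents that add atoms: none
Why: Dehydrochlorination to the chloroalkynyl ether and chlorine–lithium exchange give the lithium alkynyl ether, which is protonated and kept cold because benzyl alkynyl ethers rearrange sigmatropically on warming.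

Step 8
Reactants: 15 nerol
Product: 16 tert-butyl{[(2Z)-3,7-dimethylocta-2,6-dien-1-yl]oxy}diphenylsilane
Conditions: TBDPSCl, imidazole, CH2Cl2, 0 °C to rt
Reagents that add atoms: tert-butyl(chloro)diphenylsilane, CC(C)(C)[Si](Cl)(c1ccccc1)c1ccccc1
Why: Silylation of the primary allylic alcohol gives an ether that survives the base, hydride and mild acid steps ahead.

Step 9
Reactants: 16 tert-butyl{[(2Z)-3,7-dimethylocta-2,6-dien-1-yl]oxy}diphenylsilane
Product: 18 (4Z)-6-(TBDPSO)-4-methylhex-4-enal, via 6,7-epoxide 17 (not isolated)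
Conditions: mCPBA (1.05 equiv), NaHCO3, CH2Cl2, −20 °C; then H5IO6, THF/H2O, 0 °C
Reagents that add atoms: 3-chloroperoxybenzoic acid, OOC(=O)c1cccc(Cl)c1
Why: Prilezhaev epoxidation prefers the distal trisubstituted alkene (the 2,3-alkene is inductively deactivated and shielded by the silyloxy group), and periodic acid then opens and cleaves the epoxide to the aldehyde and acetone without touching the Z alkene.

Step 10
Reactants: 19 (R)-lactic acid
Product: 20 (2R,5R)-2-tert-butyl-5-methyl-1,3-dioxolan-4-one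
Conditions: t-BuCHO, TsOH (cat.), pentane, reflux with water separator; crystallisation from pentane/Et2O at −78 °C
Reagents that add atoms: 2,2-dimethylpropanal, CC(C)(C)C=O
Why: Acid-catalysed acetalisation under thermodynamic control favours the cis acetal, which is purified by cold crystallisation and stores the lactic acid chirality at the acetal carbon.

Step 11
Reactants: 20 (2R,5R)-2-tert-butyl-5-methyl-1,3-dioxolan-4-one; 18 (4Z)-6-(TBDPSO)-4-methylhex-4-enal
Product: 22 (2R,5S)-2-tert-butyl-5-[(1S,4Z)-6-(TBDPSO)-1-hydroxy-4-methylhex-4-en-1-yl]-5-methyl-1,3-dioxolan-4-one, via lithium enolate 21 (not isolated)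
Conditions: LiN(iPr)2, THF, −78 °C; then 18, −78 °C; AcOH quench at −78 °C
Reagents that add atoms: none
Why: In this aldol with self-regeneration of the stereocentre the enolate is attacked anti to tert-butyl, so C7 keeps the lactic acid configuration, and a Zimmerman–Traxler chair (aldehyde chain equatorial, enolate methyl cis to OLi) should favour the 6S alcohol, the C6 epimer being removed by chromatography.

Step 12
Reactants: 22 (2R,5S)-2-tert-butyl-5-[(1S,4Z)-6-(TBDPSO)-1-hydroxy-4-methylhex-4-en-1-yl]-5-methyl-1,3-dioxolan-4-one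
Product: 23 (2R,3S,6Z)-8-(TBDPSO)-2,6-dimethyloct-6-ene-1,2,3-triol
Conditions: LiAlH4, THF, 0 °C
Reagents that add atoms: none
Why: Hydride reduction of the acetal-lactone collapses the ring with loss of pivalaldehyde (reduced to neopentyl alcohol) and frees the triol without touching C6, C7, the alkene or the silyl ether.

Step 13
Reactants: 23 (2R,3S,6Z)-8-(TBDPSO)-2,6-dimethyloct-6-ene-1,2,3-triol
Product: 24 (1S,4Z)-6-(TBDPSO)-4-methyl-1-[(4R)-2,2,4-trimethyl-1,3-dioxolan-4-yl]hex-4-en-1-ol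
Conditions: 2,2-dimethoxypropane, PPTS (cat.), CH2Cl2, 0 °C to rt
Reagents that add atoms: 2,2-dimethoxypropane, COC(C)(C)OC
Why: Acid-catalysed transacetalisation should close the dioxolane across the primary C8 and tertiary C7 hydroxyls (entered through the fast primary hydroxyl and free of the cis 4,5-clash of the C6/C7 alternative), leaving only the C6 hydroxyl free.

Step 14
Reactants: 24 (1S,4Z)-6-(TBDPSO)-4-methyl-1-[(4R)-2,2,4-trimethyl-1,3-dioxolan-4-yl]hex-4-en-1-ol; 9 (5Z)-2-bromo-7-(TBDPSO)-6-methylhept-5-enoic acid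
Product: 26 methyl (5Z)-7-(TBDPSO)-6-methyl-2-{[(1S,4Z)-6-(TBDPSO)-4-methyl-1-[(4R)-2,2,4-trimethyl-1,3-dioxolan-4-yl]hex-4-en-1-yl]oxy}hept-5-enoate (C11 epimers), via ether acid 25 (not isolated)
Conditions: NaH (4 equiv), THF/DMF, 0 to 50 °C; then MeI, rt
Reagents that add atoms: iodomethane, CI
Why: In this Williamson etherification the sodium alkoxide of 24 displaces bromide from the sodium carboxylate of 9 by SN2 (the carboxylate shuts off enolisation and ester condensation, as in classical 2-halo acid etherifications of hindered secondary alkoxides), and methyl iodide then esterifies the carboxylate in the same flask.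

Step 15
Reactants: 26 methyl ester acetonide (C11 epimers)
Product: 27 methyl (5Z)-7-(TBDPSO)-2-{[(2R,3S,6Z)-8-(TBDPSO)-1,2-dihydroxy-2,6-dimethyloct-6-en-3-yl]oxy}-6-methylhept-5-enoate (C11 epimers)
Conditions: AcOH/H2O/THF (3:1:1), 40 °C
Reagents that add atoms: none
Why: Mild acid hydrolysis of the terminal acetonide frees the C7/C8 diol while the primary TBDPS ethers and the methyl ester are stable.

Step 16
Reactants: 27 C7/C8 diol methyl ester
Product: 28 bis(triethylsilyl) ether of 27 (TESO on C7 and C8; 6S,7R)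
Conditions: Et3SiOTf (3 equiv), 2,6-lutidine, CH2Cl2, −78 to 0 °C
Reagents that add atoms: triethylsilyl trifluoromethanesulfonate, CC[Si](CC)(CC)OS(=O)(=O)C(F)(F)F
Why: Silylation with the silyl triflate reaches the tertiary C7 hydroxyl as well as the primary one, and the non-chelating C7–OTES is what the later carbonyl addition needs.

Step 17
Reactants: 28 bis(triethylsilyl) ether
Product: 29 C8 aldehyde with C7–OTES (methyl ester; 6S,7S; C11 epimers)
Conditions: (COCl)2, DMSO, CH2Cl2, −78 to −30 °C; then Et3N, −78 °C to rt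
Reagents that add atoms: none
Why: Swern oxidation acts directly on the primary triethylsilyl ether (chlorosulfonium-induced desilylation, then oxidation) while the hindered tertiary silyl ether is inert, and C7 carries no hydrogen that could epimerise.

Step 18
Reactants: 29 C8 aldehyde with C7–OTES; 14 1-[(ethynyloxy)methyl]-4-methoxybenzene
Product: 32 allylic alcohol C8(OH)–C9H=C10H–OPMB (methyl ester; 9E; 6S,7R,8R; C11 epimers), via alkenylzirconocene chloride 30 (not isolated), via alkenyl(methyl)zinc 31 (not isolated)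
Conditions: 14, Cp2Zr(H)Cl, CH2Cl2, rt; Me2Zn, PhMe, −65 °C; then 29, −65 to 0 °C; aq. NaHCO3
Reagents that add atoms: none
Why: Syn hydrozirconation of the terminal alkynyl ether fixes the E geometry, zirconium-to-zinc transmetalation gives an ester-tolerant nucleophile, and its 1,2-addition should follow the polar Felkin–Anh model (C7–OTES anti to the nucleophile, which passes the C7 methyl and not the C6 branch) to set 8R, the silyl ether disfavouring the Cram chelate that would give 8S.

Step 19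
Reactants: 32 allylic alcohol methyl ester
Product: 33 seco acid (free C17 carboxylic acid of 32; 6S,7R,8R)
Conditions: LiOH, THF/MeOH/H2O, rt; then NaH2PO4 buffer (pH 5)
Reagents that add atoms: lithium hydroxide, [Li+].[OH-]
Why: Saponification of the methyl ester is compatible with the base-stable enol ether and silyl ethers, and the buffered work-up protects the acid-labile gamma-alkoxyallyl alcohol.

Step 20
Reactants: 33 seco acid
Product: 34 (5S,6S,7R)-7-[(E)-2-(PMBO)ethenyl]-6-methyl-6-(TESO)-3-[(3Z)-5-(TBDPSO)-4-methylpent-3-en-1-yl]-5-[(3Z)-5-(TBDPSO)-3-methylpent-3-en-1-yl]-1,4-dioxepan-2-one (C11 epimers; chain 6S,7S,8R)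
Conditions: 2,4,6-Cl3C6H2COCl, Et3N, DMAP, PhMe, rt, high dilution
Reagents that add atoms: none
Why: Yamaguchi lactonisation through the mixed trichlorobenzoic anhydride and DMAP acyl transfer closes the seven-membered lactone onto the only free hydroxyl (C8) under basic conditions that spare the gamma-alkoxyallyl system.

Step 21
Reactants: 34 1,4-dioxepan-2-one (C11 epimers)
Product: 37 (2R,3S,6R,7S)-3-(PMBO)-6-methyl-6-(TESO)-2-[(3Z)-5-(TBDPSO)-4-methylpent-3-en-1-yl]-7-[(3Z)-5-(TBDPSO)-3-methylpent-3-en-1-yl]-2,3,6,7-tetrahydrooxepine-2-carboxylic acid (chain 6S,7R,10S,11R), via cyclic silyl ketene acetal 35 (not isolated), via trimethylsilyl ester 36 (not isolated)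
Conditions: KN(SiMe3)2, Me3SiCl/Et3N (premixed), THF, −78 °C; then rt to 70 °C (PhMe); aq. citric acid
Reagents that add atoms: none
Why: KN(SiMe3)2 removes the C11 proton of either epimer in the presence of Me3SiCl and O-silylation gives the cyclic ketene acetal 35, whose geometry (both ring oxygens cis) is fixed by the seven-membered ring. On warming, a concerted suprafacial [3,3] sigmatropic shift (Ireland–Claisen rearrangement) breaks O8–C8 and forms C10–C11; the closest known reaction is the Ireland–Claisen transposition of 6-alkenyl-1,4-dioxan-2-ones into dihydropyran-2-carboxylic acids, run here on the lactone one atom larger. The oxepene is closed by this pericyclic C–C bond formation between the ketene acetal carbon and the enol ether terminus as the lactone C–O bond opens, through a bicyclo[3.2.2]-like boat, the only geometry that the three-atom tether O6–C6–C7 and a cis ring alkene allow (a chair would require a trans-cycloheptene). At C11 the tether holds the allyl unit over the ketene acetal face fixed by the 8R centre, so 8R is relayed to 11R, and at C10 the (E)-enol ether places OPMB outward in the boat, cis to the carboxyl, which should give 10S. The step needs rearrangement to outrun ketene-forming fragmentation or elimination (secured by in situ Me3SiCl trapping at −78 °C and by the absence of a leaving group on C12) and boat over chair (secured by the ring).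

Step 22
Reactants: 37 oxepene acid
Product: 38 oxepane acid, the 8,9-dihydro derivative of 37 (oxepane-2-carboxylic acid; 6S,7R,10S,11R)
Conditions: 2-nitrobenzenesulfonohydrazide, Et3N, CH2Cl2, rt
Reagents that add atoms: none
Why: Diimide generated in situ reduces the cis-disubstituted ring alkene much faster than the two trisubstituted side-chain alkenes and cannot hydrogenolyse the PMB ether.

Step 23
Reactants: 38 oxepane acid
Product: 39 C7 hydroxy acid (TES removed; TBDPS and PMB kept)
Conditions: HF·pyridine, pyridine, THF, 0 °C to rt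
Reagents that add atoms: none
Why: Buffered fluoride desilylation cleaves the triethylsilyl ether far faster than the primary TBDPS ethers and frees the tertiary C7 hydroxyl cis to the carboxyl.

Step 24
Reactants: 39 C7 hydroxy acid
Product: 40 bridged lactone with 6,8-dioxabicyclo[3.2.2]nonan-7-one core (C10–OPMB; C1 and C16 TBDPS ethers; 6S,7R,10S,11R)
Conditions: 2,4,6-Cl3C6H2COCl, Et3N, DMAP, PhMe, rt to 80 °C
Reagents that add atoms: none
Why: In this Yamaguchi lactonisation the activated C11 carboxyl and the cis tertiary C7 hydroxyl are 1,4-related across the ring oxygen, so the six-membered lactone bridge should close, and no other hydroxyl is free.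

Step 25
Reactants: 40 bridged lactone PMB ether
Product: 41 C10 alcohol (bridged lactone; C1 and C16 TBDPS ethers)
Conditions: DDQ, CH2Cl2/pH 7 buffer, 0 °C
Reagents that add atoms: none
Why: Oxidative cleavage of the PMB ether by DDQ is done while both allylic alcohols are still silylated, so they cannot be oxidised to enals.

Step 26
Reactants: 41 C10 alcohol bis-TBDPS ether
Product: 42 CNP0105745.1
Conditions: Bu4NF, AcOH, THF, 0 °C to rt
Reagents that add atoms: none
Why: Fluoride desilylation of both primary TBDPS ethers, buffered with acetic acid so that the beta-hydroxy lactone is not exposed to alkoxide (retro-aldol or lactone opening), should give the target.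

**Compound list**
1 | prop-2-yn-1-ol | C#CCO | starting material
2 | bromomagnesium (2Z)-3-(bromomagnesio)-2-methylprop-2-en-1-olate | Br[Mg]/C=C(/C)CO[Mg]Br | intermediate (not isolated)
3 | (2Z)-3-iodo-2-methylprop-2-en-1-ol | I/C=C(/C)CO | intermediate
4 | tert-butyl{[(2Z)-3-iodo-2-methylprop-2-en-1-yl]oxy}diphenylsilane | I/C=C(/C)CO[Si](c1ccccc1)(c1ccccc1)C(C)(C)C | intermediate
5 | (4-ethoxy-4-oxobutyl)zinc bromide | CCOC(=O)CCC[Zn]Br | starting material
6 | ethyl (5Z)-7-(TBDPSO)-6-methylhept-5-enoate | CCOC(=O)CCC/C=C(/C)CO[Si](c1ccccc1)(c1ccccc1)C(C)(C)C | intermediate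
7 | lithium enolate of 6 | CCOC(O[Li])=CCC/C=C(/C)CO[Si](c1ccccc1)(c1ccccc1)C(C)(C)C | intermediate (not isolated)
8 | ethyl (5Z)-2-bromo-7-(TBDPSO)-6-methylhept-5-enoate, racemic | CCOC(=O)C(Br)CC/C=C(/C)CO[Si](c1ccccc1)(c1ccccc1)C(C)(C)C | intermediate
9 | (5Z)-2-bromo-7-(TBDPSO)-6-methylhept-5-enoic acid, racemic | OC(=O)C(Br)CC/C=C(/C)CO[Si](c1ccccc1)(c1ccccc1)C(C)(C)C | intermediate
10 | (4-methoxyphenyl)methanol | COc1ccc(CO)cc1 | starting material
11 | trichloroethene | ClC=C(Cl)Cl | starting material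
12 | 1-({[(E)-1,2-dichloroethenyl]oxy}methyl)-4-methoxybenzene | COc1ccc(CO/C(Cl)=C\Cl)cc1 | intermediate
13 | lithium [(4-methoxybenzyl)oxy]acetylide | [Li]C#COCc1ccc(OC)cc1 | intermediate (not isolated)
14 | 1-[(ethynyloxy)methyl]-4-methoxybenzene | C#COCc1ccc(OC)cc1 | intermediate
15 | nerol, (2Z)-3,7-dimethylocta-2,6-dien-1-ol | CC(C)=CCC/C(C)=C\CO | starting material
16 | tert-butyl{[(2Z)-3,7-dimethylocta-2,6-dien-1-yl]oxy}diphenylsilane | CC(C)=CCC/C(C)=C\CO[Si](c1ccccc1)(c1ccccc1)C(C)(C)C | intermediate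
17 | 6,7-epoxide of 16, racemic at the epoxide | CC1(C)OC1CC/C(C)=C\CO[Si](c2ccccc2)(c2ccccc2)C(C)(C)C | intermediate (not isolated)
18 | (4Z)-6-(TBDPSO)-4-methylhex-4-enal | O=CCC/C(C)=C\CO[Si](c1ccccc1)(c1ccccc1)C(C)(C)C | intermediate
19 | (R)-lactic acid | C[C@@H](O)C(=O)O | starting material
20 | (2R,5R)-2-tert-butyl-5-methyl-1,3-dioxolan-4-one | C[C@H]1O[C@@H](C(C)(C)C)OC1=O | intermediate
21 | lithium enolate of 20, (2R) | CC1=C(O[Li])O[C@H](C(C)(C)C)O1 | intermediate (not isolated)
22 | (2R,5S)-2-tert-butyl-5-[(1S,4Z)-6-(TBDPSO)-1-hydroxy-4-methylhex-4-en-1-yl]-5-methyl-1,3-dioxolan-4-one | C[C@@]1([C@@H](O)CC/C(C)=C\CO[Si](c2ccccc2)(c2ccccc2)C(C)(C)C)O[C@@H](C(C)(C)C)OC1=O | intermediate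
23 | (2R,3S,6Z)-8-(TBDPSO)-2,6-dimethyloct-6-ene-1,2,3-triol | OC[C@@](C)(O)[C@@H](O)CC/C(C)=C\CO[Si](c1ccccc1)(c1ccccc1)C(C)(C)C | intermediate
24 | (1S,4Z)-6-(TBDPSO)-4-methyl-1-[(4R)-2,2,4-trimethyl-1,3-dioxolan-4-yl]hex-4-en-1-ol | CC1(C)OC[C@](C)([C@@H](O)CC/C(C)=C\CO[Si](c2ccccc2)(c2ccccc2)C(C)(C)C)O1 | intermediate
25 | (5Z)-7-(TBDPSO)-6-methyl-2-{[(1S,4Z)-6-(TBDPSO)-4-methyl-1-[(4R)-2,2,4-trimethyl-1,3-dioxolan-4-yl]hex-4-en-1-yl]oxy}hept-5-enoic acid, C11 epimers | OC(=O)C(CC/C=C(/C)CO[Si](c1ccccc1)(c1ccccc1)C(C)(C)C)O[C@@H](CC/C(C)=C\CO[Si](c1ccccc1)(c1ccccc1)C(C)(C)C)[C@@]1(C)COC(C)(C)O1 | intermediate (not isolated)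
26 | methyl ester of 25, C11 epimers | COC(=O)C(CC/C=C(/C)CO[Si](c1ccccc1)(c1ccccc1)C(C)(C)C)O[C@@H](CC/C(C)=C\CO[Si](c1ccccc1)(c1ccccc1)C(C)(C)C)[C@@]1(C)COC(C)(C)O1 | intermediate
27 | methyl (5Z)-7-(TBDPSO)-2-{[(2R,3S,6Z)-8-(TBDPSO)-1,2-dihydroxy-2,6-dimethyloct-6-en-3-yl]oxy}-6-methylhept-5-enoate, C11 epimers | COC(=O)C(CC/C=C(/C)CO[Si](c1ccccc1)(c1ccccc1)C(C)(C)C)O[C@@H](CC/C(C)=C\CO[Si](c1ccccc1)(c1ccccc1)C(C)(C)C)[C@](C)(O)CO | intermediate
28 | bis(triethylsilyl) ether of 27 (chain 6S,7R) | COC(=O)C(CC/C=C(/C)CO[Si](c1ccccc1)(c1ccccc1)C(C)(C)C)O[C@@H](CC/C(C)=C\CO[Si](c1ccccc1)(c1ccccc1)C(C)(C)C)[C@](C)(O[Si](CC)(CC)CC)CO[Si](CC)(CC)CC | intermediate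
29 | methyl (5Z)-7-(TBDPSO)-2-{[(2S,3S,6Z)-8-(TBDPSO)-2,6-dimethyl-1-oxo-2-(TESO)oct-6-en-3-yl]oxy}-6-methylhept-5-enoate (chain 6S,7S), C11 epimers | COC(=O)C(CC/C=C(/C)CO[Si](c1ccccc1)(c1ccccc1)C(C)(C)C)O[C@@H](CC/C(C)=C\CO[Si](c1ccccc1)(c1ccccc1)C(C)(C)C)[C@](C)(O[Si](CC)(CC)CC)C=O | intermediate
30 | chlorobis(cyclopentadienyl)[(E)-2-(PMBO)ethenyl]zirconium | COc1ccc(CO/C=C/[Zr](Cl)(C2C=CC=C2)C2C=CC=C2)cc1 | intermediate (not isolated)
31 | methyl[(E)-2-(PMBO)ethenyl]zinc | COc1ccc(CO/C=C/[Zn]C)cc1 | intermediate (not isolated)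
32 | methyl ester allylic alcohol, C8(OH)–C9H=C10H–OPMB (9E; chain 6S,7R,8R), C11 epimers | COC(=O)C(CC/C=C(/C)CO[Si](c1ccccc1)(c1ccccc1)C(C)(C)C)O[C@@H](CC/C(C)=C\CO[Si](c1ccccc1)(c1ccccc1)C(C)(C)C)[C@](C)(O[Si](CC)(CC)CC)[C@H](O)/C=C/OCc1ccc(OC)cc1 | intermediate
33 | seco acid, free C17 acid of 32 (chain 6S,7R,8R), C11 epimers | OC(=O)C(CC/C=C(/C)CO[Si](c1ccccc1)(c1ccccc1)C(C)(C)C)O[C@@H](CC/C(C)=C\CO[Si](c1ccccc1)(c1ccccc1)C(C)(C)C)[C@](C)(O[Si](CC)(CC)CC)[C@H](O)/C=C/OCc1ccc(OC)cc1 | intermediate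
34 | (5S,6S,7R)-7-[(E)-2-(PMBO)ethenyl]-6-methyl-6-(TESO)-3-[(3Z)-5-(TBDPSO)-4-methylpent-3-en-1-yl]-5-[(3Z)-5-(TBDPSO)-3-methylpent-3-en-1-yl]-1,4-dioxepan-2-one, C11 epimers | C/C(=C/CCC1O[C@@H](CC/C(C)=C\CO[Si](c3ccccc3)(c3ccccc3)C(C)(C)C)[C@](C)(O[Si](CC)(CC)CC)[C@@H](/C=C/OCc2ccc(OC)cc2)OC1=O)CO[Si](c1ccccc1)(c1ccccc1)C(C)(C)C | intermediate (precursor of the key step)
35 | cyclic trimethylsilyl ketene acetal of 34 (C11=C17, OSiMe3 on C17) | C/C(=C/CCC1O[C@@H](CC/C(C)=C\CO[Si](c3ccccc3)(c3ccccc3)C(C)(C)C)[C@](C)(O[Si](CC)(CC)CC)[C@@H](/C=C/OCc2ccc(OC)cc2)OC=1O[Si](C)(C)C)CO[Si](c1ccccc1)(c1ccccc1)C(C)(C)C | intermediate (not isolated)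
36 | trimethylsilyl ester of 37 | C/C(=C/CC[C@@]1(C(=O)O[Si](C)(C)C)O[C@@H](CC/C(C)=C\CO[Si](c3ccccc3)(c3ccccc3)C(C)(C)C)[C@](C)(O[Si](CC)(CC)CC)/C=C\[C@@H]1OCc2ccc(OC)cc2)CO[Si](c1ccccc1)(c1ccccc1)C(C)(C)C | intermediate (not isolated)
37 | (2R,3S,6R,7S)-3-(PMBO)-6-methyl-6-(TESO)-2-[(3Z)-5-(TBDPSO)-4-methylpent-3-en-1-yl]-7-[(3Z)-5-(TBDPSO)-3-methylpent-3-en-1-yl]-2,3,6,7-tetrahydrooxepine-2-carboxylic acid | C/C(=C/CC[C@@]1(C(=O)O)O[C@@H](CC/C(C)=C\CO[Si](c3ccccc3)(c3ccccc3)C(C)(C)C)[C@](C)(O[Si](CC)(CC)CC)/C=C\[C@@H]1OCc2ccc(OC)cc2)CO[Si](c1ccccc1)(c1ccccc1)C(C)(C)C | intermediate (product of the key step)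
38 | (2R,3S,6R,7S)-oxepane-2-carboxylic acid, the 8,9-dihydro derivative of 37 | C/C(=C/CC[C@@]1(C(=O)O)O[C@@H](CC/C(C)=C\CO[Si](c3ccccc3)(c3ccccc3)C(C)(C)C)[C@](C)(O[Si](CC)(CC)CC)CC[C@@H]1OCc2ccc(OC)cc2)CO[Si](c1ccccc1)(c1ccccc1)C(C)(C)C | intermediate
39 | C7 hydroxy acid, 38 without the TES group | C/C(=C/CC[C@@]1(C(=O)O)O[C@@H](CC/C(C)=C\CO[Si](c3ccccc3)(c3ccccc3)C(C)(C)C)[C@](C)(O)CC[C@@H]1OCc2ccc(OC)cc2)CO[Si](c1ccccc1)(c1ccccc1)C(C)(C)C | intermediate
40 | bridged lactone, 6,8-dioxabicyclo[3.2.2]nonan-7-one core, C10–OPMB, C1 and C16 TBDPS ethers (chain 6S,7R,10S,11R) | C/C(=C/CC[C@@]12O[C@@H](CC/C(C)=C\CO[Si](c3ccccc3)(c3ccccc3)C(C)(C)C)[C@@](C)(CC[C@@H]1OCc4ccc(OC)cc4)OC2=O)CO[Si](c1ccccc1)(c1ccccc1)C(C)(C)C | intermediate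
41 | bridged lactone with free C10–OH, C1 and C16 TBDPS ethers | C/C(=C/CC[C@@]12O[C@@H](CC/C(C)=C\CO[Si](c3ccccc3)(c3ccccc3)C(C)(C)C)[C@@](C)(CC[C@@H]1O)OC2=O)CO[Si](c1ccccc1)(c1ccccc1)C(C)(C)C | intermediate
42 | CNP0105745.1 (chain 2Z,6S,7R,10S,11R,14Z) | C/C(=C/CC[C@@]12O[C@@H](CC/C(C)=C\CO)[C@@](C)(CC[C@@H]1O)OC2=O)CO | target

**Step count and risks**

Total: 26 steps. Longest linear sequence: 18 steps (nerol to the target: steps 8, 9 and 11–26).

Steps most likely to fail:

Step 14 (etherification). The SN2 displacement at the secondary bromide by the hindered C6 alkoxide may be slow, so that dehydrobromination of the bromo carboxylate takes over. The fallback sets out from 6 and 24 and comes back at 26. The potassium enolate of 6 is hydroxylated with 2-(phenylsulfonyl)-3-phenyloxaziridine to the ethyl 2-hydroxy ester F1, which Tf2O/2,6-lutidine converts into the ethyl 2-(trifluoromethylsulfonyloxy) ester F2. The sodium alkoxide of 24 displaces the far better leaving group at −40 °C to give the ethyl ester acetonide F3. Saponification gives the ether acid 25, and K2CO3/MeI returns to 26.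

Step 18 (alkenylzinc addition). Facial selectivity at C8 may be poor if chelation of zinc by O6 or the ester competes with the Felkin–Anh mode. The fallback sets out from 32 obtained as a C8-epimer mixture and comes back at 32. Oxidation with Dess–Martin periodinane/NaHCO3 gives the (E)-beta-alkoxy enone F8, which is reduced under reagent control by a Corey–Bakshi–Shibata reduction (oxazaborolidine, catecholborane, −78 °C). The (S)-configured B-methyl catalyst is expected to give 8R if the fully substituted C7 acts as the large carbonyl substituent; this assignment would have to be checked.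

Step 21 (Ireland–Claisen). The hindered C11 may resist enolisation, or the ketene acetal may fragment (loss of the C8 alkoxide as a ketene forms) or hydrolyse back before it reaches the strained boat. The fallback sets out from 29 and comes back at 37, giving up the stereochemical relay. Wittig methylenation (Ph3P=CH2) gives the C8 vinyl compound F4. Aldol addition of its lithium ester enolate to acrolein forms C10–C11 and gives the diene alcohol F5 as a diastereomer mixture. PMB trichloroacetimidate with catalytic acid gives the PMB ether F6. Ring-closing metathesis with the second-generation Grubbs catalyst closes C8=C9 to the oxepene methyl ester F7, from which the wanted isomer is separated. Saponification gives 37.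

**Further compounds**
F1 | step 14 | ethyl (5Z)-7-(TBDPSO)-2-hydroxy-6-methylhept-5-enoate, racemic | CCOC(=O)C(O)CC/C=C(/C)CO[Si](c1ccccc1)(c1ccccc1)C(C)(C)C
F2 | step 14 | ethyl (5Z)-7-(TBDPSO)-6-methyl-2-(trifluoromethylsulfonyloxy)hept-5-enoate, racemic | CCOC(=O)C(OS(=O)(=O)C(F)(F)F)CC/C=C(/C)CO[Si](c1ccccc1)(c1ccccc1)C(C)(C)C
F3 | step 14 | ethyl ester analogue of 26, C11 epimers | CCOC(=O)C(CC/C=C(/C)CO[Si](c1ccccc1)(c1ccccc1)C(C)(C)C)O[C@@H](CC/C(C)=C\CO[Si](c1ccccc1)(c1ccccc1)C(C)(C)C)[C@@]1(C)COC(C)(C)O1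
F8 | step 18 | methyl ester (E)-beta-alkoxy enone, C8 ketone of 32 | COC(=O)C(CC/C=C(/C)CO[Si](c1ccccc1)(c1ccccc1)C(C)(C)C)O[C@@H](CC/C(C)=C\CO[Si](c1ccccc1)(c1ccccc1)C(C)(C)C)[C@](C)(O[Si](CC)(CC)CC)C(=O)/C=C/OCc1ccc(OC)cc1
F4 | step 21 | C8 vinyl compound, methylenation product of 29 | COC(=O)C(CC/C=C(/C)CO[Si](c1ccccc1)(c1ccccc1)C(C)(C)C)O[C@@H](CC/C(C)=C\CO[Si](c1ccccc1)(c1ccccc1)C(C)(C)C)[C@](C)(O[Si](CC)(CC)CC)C=C
F5 | step 21 | acrolein aldol adduct, wanted (10S,11R) isomer drawn | COC(=O)[C@@](CC/C=C(/C)CO[Si](c1ccccc1)(c1ccccc1)C(C)(C)C)([C@@H](O)C=C)O[C@@H](CC/C(C)=C\CO[Si](c1ccccc1)(c1ccccc1)C(C)(C)C)[C@](C)(O[Si](CC)(CC)CC)C=C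
F6 | step 21 | C10 PMB ether of F5 | COC(=O)[C@@](CC/C=C(/C)CO[Si](c1ccccc1)(c1ccccc1)C(C)(C)C)([C@@H](OCc1ccc(OC)cc1)C=C)O[C@@H](CC/C(C)=C\CO[Si](c1ccccc1)(c1ccccc1)C(C)(C)C)[C@](C)(O[Si](CC)(CC)CC)C=C
F7 | step 21 | methyl ester of 37 | C/C(=C/CC[C@@]1(C(=O)OC)O[C@@H](CC/C(C)=C\CO[Si](c3ccccc3)(c3ccccc3)C(C)(C)C)[C@](C)(O[Si](CC)(CC)CC)/C=C\[C@@H]1OCc2ccc(OC)cc2)CO[Si](c1ccccc1)(c1ccccc1)C(C)(C)C
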